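The vessel is a closed, stirred flask in which free base releases the nucleophile from its protonated form, and the nucleophile then meets the electrophile.

electrophile 0.18 M; protonated nucleophile 0.360 M; time 40 h

    electrophile + nucleophile → acid set free + target (k1 = 4.1 × 10⁻⁵ M⁻¹ s⁻¹)
    nucleophile + acid set free ⇌ protonated nucleophile, settled at all times (K2 = 6100 M⁻¹)
    acid set free + free base ⇌ salt of the base (K3 = 520 M⁻¹, k3 = 0.0011 M⁻¹ s⁻¹)
    electrophile + target ⇌ idle adduct, settled at all times (K4 = 220 M⁻¹)
    crystals ⇌ target, rate k5*(cs5 - [target]) while solid is left; crystals form when [target] > cs5 (cs5 = 11 mM, k5 = 1.5 × 10⁻⁴ s⁻¹)
    electrophile → decomposition product (k6 = 7.2 × 10⁻⁹ s⁻¹)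

- in percentages every species weighs as the electrophile in it: one idle adduct counts as two
- for target the idle adduct and crystals are counted in
- as a solid, counted per litre of solution: crystals
- the amount of free base is what is sought; it is there from the start
- in an amount of target, one idle adduct counts as one target
- what has gone from electrophile into another species counts as reacted, even if it can come back
- run time (flask): 40 h

* the concentration of free base at which the part of the electrophile that has reacted at 40 h is just 50%, in M

On the first rung stand the balances, kept at all times. At the mark of 50% reacted, 0.0900 M of electrophile remains, and its product with the adduct constant is 19.8. So at the mark nearly all of the target sits as idle adduct. The mark therefore needs a target amount of 0.0461 M. Of this, 2.22 mM is dissolved, less than the solubility of 11 mM, so this reckoning holds no crystals. Free acid is tied to the free nucleophile, n, through the protonation balance.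

On the next rung n moves. Each acid taken by the base frees one nucleophile, while each target costs 2: one coupled, one protonated by the acid set free. Supply falls as n rises, and use grows with n. With use dropped, at the early end, n squared grows in step with time. At the late end this reckoning sets supply equal to use, which gives a plateau.

Joining the ends at the midway electrophile, 0.135 M, gives a rise with time constant τ of 12.5 h, shorter than the run, and a lag of 7.70 h. Further out stands decomposition, with a half-life of 26700 h, far beyond the run.

The carried quantity is n*, the plateau of free nucleophile that makes the needed target in the run less the lag: 0.0716 M. At the end, protonated nucleophile stands near 0.242 M. Supply equal to use at n*, with protonated nucleophile midway between charge and end, asks for 1.05 M of base. The salt ends near 0.164 M. Base spent and acid returned by the salt grow through the run, and taking them at half their end value adds 0.366 M. This reckoning gives 1.41 M.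

The forecast stands lower, at 1.25 M within 0.9 M to 1.8 M, noting that “the base takes up acid so slowly”.

The flask needs 1.52 M of free base. At 20.0 h the step to target has 53% of its turnover up to 40 h behind it. With that charge, salt of twice the target plus n* leaves 89.2% of the charged free base still free, and the flask shows 89.5% at 40.0 h.

All constants were chosen freely; the result is computed.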